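**Strategy**
1. Numbering: ring C1 (C=O), C2=C3, C4 (CHMe), C5 (CHOH), C6 (CMe2); side chain C7 (CHOH), C8 (CHN); carbons of the acid carry a prime.
2. Cuts: first the amide N–C1′, then the ring double bond C2=C3 (aldol condensation read backwards, giving an open chain with a C1 ketone and a C3 aldehyde), then C2–C7 and C5–C6 (two aldol bonds). In the acid: C2′–C3′ (Johnson–Claisen), C4′–C5′ (vinyl addition), C6′–C7′ (allylation) and C9′–CH3 (conjugate addition).
3. Forward order: C5–C6 by Mukaiyama aldol, C2–C7 by lithium enolate aldol, closure of the only ring (carbocycle C1–C6) at C2/C3, release of the amine as its salt, amide bond last.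
4. Enabling feature: C6 is quaternary, so the C1 ketone can enolise only towards C2, the atom that already bears C7 and must become doubly bonded to C3. C1 and C3 stand 1,5, so attack of C2 on C3 gives the six-membered ring, and the only alternative (C4 on C1) would be a four-membered ring.
5. Stereochemistry: C4 comes from the (S)-Roche ester and C5 from Felkin–Anh addition to it. C8 comes from O-methyl-D-serine and C7 from non-chelation Felkin–Anh addition to its N,N-dibenzyl aldehyde. C9′ is set by copper-catalysed asymmetric conjugate addition, C7′ by reagent-controlled allylboration, and the E-alkene by the chair transition state of the Claisen step.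

Key step: step 14

Assumption: in step 16 the (S)-antipode of Tol-BINAP is taken, by analogy with other linear (E)-enoates, to be the one that leads to the (S)-ester. Both antipodes are sold, so the sense is checked by optical rotation on the first run, and nothing else in the route depends on it.

**Route**

Step 1
Reactants: 1 methyl (S)-3-hydroxy-2-methylpropanoate (Roche ester)
Product: 2 methyl (S)-3-(benzyloxy)-2-methylpropanoate
Conditions: BnOC(=NH)CCl3, TfOH (cat.), CH2Cl2–cyclohexane, 0 °C to rt
Reagents that add atoms: benzyl 2,2,2-trichloroacetimidate, N=C(OCc1ccccc1)C(Cl)(Cl)Cl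
Why: Acid-catalysed imidate O-benzylation needs no base, so the centre alpha to the ester (future C4) is not epimerised, and benzyl is chosen so that it leaves in step 12 together with the N-benzyl groups.

Step 2
Reactants: 2 methyl (S)-3-(benzyloxy)-2-methylpropanoate
Product: 3 (R)-3-(benzyloxy)-2-methylpropan-1-ol
Conditions: LiAlH4, Et2O, 0 °C
Reagents that add atoms: none
Why: Routine hydride reduction of an ester to the primary alcohol, which touches neither the benzyl ether nor the stereocentre (the descriptor changes only through CIP priorities).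

Step 3
Reactants: 3 (R)-3-(benzyloxy)-2-methylpropan-1-ol
Product: 4 (S)-3-(benzyloxy)-2-methylpropanal
Conditions: (COCl)2, DMSO, CH2Cl2, −78 °C; Et3N, −78 to 0 °C; used crude
Reagents that add atoms: none
Why: Swern oxidation at low temperature is the standard way to this alpha-methyl aldehyde without epimerisation, provided it is used at once and not chromatographed.

Step 4
Reactants: 5 3-methylbutan-2-one
Product: 6 3-methyl-2-(trimethylsilyloxy)but-2-ene
Conditions: Me3SiCl, NaI, Et3N, MeCN, rt; pentane extraction, fractional distillation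
Reagents that add atoms: chlorotrimethylsilane, C[Si](C)(C)Cl
Why: Thermodynamic silyl enol ether formation with Me3SiI made in situ under equilibrating conditions favours the tetrasubstituted enol ether, and the less substituted isomer is removed by distillation.

Step 5
Reactants: 4 (S)-3-(benzyloxy)-2-methylpropanal; 6 3-methyl-2-(trimethylsilyloxy)but-2-ene
Product: 7 (4R,5S)-6-(benzyloxy)-4-hydroxy-3,3,5-trimethylhexan-2-one
Conditions: BF3·OEt2, CH2Cl2, −78 °C; aq. NaHCO3
Reagents that add atoms: none
Why: Mukaiyama aldol addition through an open transition state, in which monodentate BF3 cannot chelate the benzyloxy group, so the bulky enol silane should attack the Felkin–Anh face and give the 4,5-syn adduct with (R)-C5 while forming C5–C6 and quaternary C6.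

Step 6
Reactants: 7 (4R,5S)-6-(benzyloxy)-4-hydroxy-3,3,5-trimethylhexan-2-one
Product: 8 (4R,5S)-6-(benzyloxy)-4-(tert-butyldimethylsilyloxy)-3,3,5-trimethylhexan-2-one
Conditions: TBSOTf, 2,6-lutidine, CH2Cl2, −78 to 0 °C
Reagents that add atoms: tert-butyldimethylsilyl trifluoromethanesulfonate, CC(C)(C)[Si](C)(C)OS(=O)(=O)C(F)(F)F
Why: Silyl triflate silylation copes with the crowded C5 carbinol next to quaternary C6, and the mild base does not provoke retro-aldol cleavage.

Step 7
Reactants: 9 O-methyl-D-serine
Product: 10 benzyl (R)-2-(dibenzylamino)-3-methoxypropanoate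
Conditions: BnBr, K2CO3, EtOH–H2O, 70 °C
Reagents that add atoms: benzyl bromide, BrCc1ccccc1
Why: Exhaustive N,N,O-benzylation of an amino acid with BnBr and carbonate is the standard entry to N,N-dibenzylamino aldehydes and leaves the alpha centre (future C8) intact.

Step 8
Reactants: 10 benzyl (R)-2-(dibenzylamino)-3-methoxypropanoate
Product: 11 (S)-2-(dibenzylamino)-3-methoxypropan-1-ol
Conditions: LiAlH4, THF, 0 °C
Reagents that add atoms: none
Why: Hydride reduction of the benzyl ester to the primary alcohol, with the tertiary amine and the methyl ether inert.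

Step 9
Reactants: 11 (S)-2-(dibenzylamino)-3-methoxypropan-1-ol
Product: 12 (R)-2-(dibenzylamino)-3-methoxypropanal (N,N-dibenzyl-O-methyl-D-serinal)
Conditions: (COCl)2, DMSO, CH2Cl2, −78 °C; Et3N, −78 to 0 °C; used crude
Reagents that add atoms: none
Why: Swern oxidation gives an N,N-dibenzylamino aldehyde, a class that holds its configuration well enough for direct use because the bulky tertiary amine slows enolisation.

Step 10
Reactants: 8 (4R,5S)-6-(benzyloxy)-4-(tert-butyldimethylsilyloxy)-3,3,5-trimethylhexan-2-one; 12 (R)-2-(dibenzylamino)-3-methoxypropanal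
Product: 14 (2S,3R,7S,8R)-1-(benzyloxy)-3-(tert-butyldimethylsilyloxy)-8-(dibenzylamino)-7-hydroxy-9-methoxy-2,4,4-trimethylnonan-5-one, via lithium enolate 13 (not isolated)
Conditions: LiN(i-Pr)2, THF, −78 °C; then 12, −78 °C; AcOH in THF at −78 °C
Reagents that add atoms: none
Why: Only the methyl group (C2) can be deprotonated because C6 is quaternary, and the lithium enolate aldol addition to an N,N-dibenzylamino aldehyde follows the non-chelation Felkin–Anh model (NBn2 anti to the incoming enolate), which gives the anti amino alcohol with (S)-C7, the cold acidic quench preventing retro-aldol equilibration.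

Step 11
Reactants: 14 the C7 aldol adduct
Product: 15 (2S,3R,7S,8R)-1-(benzyloxy)-3,7-bis(tert-butyldimethylsilyloxy)-8-(dibenzylamino)-9-methoxy-2,4,4-trimethylnonan-5-one
Conditions: TBSOTf, 2,6-lutidine, CH2Cl2, 0 °C
Reagents that add atoms: tert-butyldimethylsilyl trifluoromethanesulfonate, CC(C)(C)[Si](C)(C)OS(=O)(=O)C(F)(F)F
Why: Silyl triflate silylation caps the C7 aldol hydroxyl, which shuts off retro-aldol cleavage and makes the C7 oxygen a poor leaving group for step 14.

Step 12
Reactants: 15 the bis-silyl dibenzylamine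
Product: 17 tert-butyl [(2R,3S,7R,8S)-3,7-bis(tert-butyldimethylsilyloxy)-9-hydroxy-1-methoxy-6,6,8-trimethyl-5-oxononan-2-yl]carbamate, via free amino alcohol 16 (not isolated)
Conditions: H2, Pd(OH)2/C, Boc2O, EtOAc, rt
Reagents that add atoms: di-tert-butyl dicarbonate, CC(C)(C)OC(=O)OC(=O)OC(C)(C)C
Why: Hydrogenolysis over Pd(OH)2/C removes both N-benzyl groups and the O-benzyl group in one operation, Boc2O traps the primary amine before it can condense with the hindered C1 ketone, and EtOAc as solvent spares the silyl ethers.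

Step 13
Reactants: 17 the N-Boc hydroxy ketone
Product: 18 tert-butyl [(2R,3S,7R,8R)-3,7-bis(tert-butyldimethylsilyloxy)-1-methoxy-6,6,8-trimethyl-5,9-dioxononan-2-yl]carbamate (linear keto aldehyde)
Conditions: Dess–Martin periodinane, CH2Cl2, 0 °C to rt; used directly
Reagents that add atoms: none
Why: Dess–Martin oxidation is fast and essentially neutral, takes the primary alcohol (through the open form of any lactol with C1) to the C3 aldehyde and does not epimerise C4.

Step 14
Reactants: 18 the linear keto aldehyde
Product: 20 tert-butyl {(1S,2R)-1-(tert-butyldimethylsilyloxy)-1-[(3S,4R)-4-(tert-butyldimethylsilyloxy)-3,5,5-trimethyl-6-oxocyclohex-1-en-1-yl]-3-methoxypropan-2-yl}carbamate, via C3 dibenzylamino ketone 19 (not isolated)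
Conditions: Bn2NH2+ CF3CO2− (30 mol %), 4 Å molecular sieves, toluene, 45 °C
Reagents that add atoms: none
Why: The ammonium salt turns the C3 aldehyde reversibly into its iminium ion while the same buffer enolises the C1 ketone, the enol carbon C2 adds to C3 to give 19, and the protonated C3 amino group then leaves by E1cB, so the new C2–C3 bond ends as the C2=C3 double bond. The closest known reaction type is the aldol condensation of a 1,5-keto aldehyde to a cyclohexenone under secondary ammonium carboxylate catalysis, that is the ring-closing half of a Robinson annulation, with the amine-salt alpha-methylenation of ketones as its intermolecular counterpart. The one ring formed, carbocycle C1–C6, closes in the 6-(enolendo)-exo-trig mode and is helped by the Thorpe–Ingold effect of the gem-dimethyl group at C6. No lasting stereocentre is created, since C2 and C3 of 19 become sp2, and C4, C5, C7 and C8 are carried through unchanged. The site of enolisation is fixed by quaternary C6 (alpha hydrogens only at C2), and the direction of elimination is fixed because C3 carries an ammonium leaving group whereas C7 and C5 carry only silyloxy groups. The integrity of C4 requires closure to be faster than enamine formation at the aldehyde, which the alpha branch at C4, the hindered weakly basic amine and the moderate temperature should ensure, and after closure C4 is no longer alpha to a carbonyl group.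

Step 15
Reactants: 20 the protected cyclohexenone head group
Product: 21 (4S,5R)-2-[(1S,2R)-2-amino-1-hydroxy-3-methoxypropyl]-5-hydroxy-4,6,6-trimethylcyclohex-2-en-1-one hydrochloride
Conditions: HCl (3 M in MeOH), 0 °C to rt; evaporation, trituration with Et2O
Reagents that add atoms: hydrogen chloride, Cl
Why: Acidic solvolysis removes the tert-butyl carbamate and both silyl ethers in one operation while nitrogen stays protonated and so cannot add to C1 or C3, and ionisation at C7 is disfavoured by the neighbouring ammonium group and the electron-poor alkene.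

Step 16
Reactants: 22 methyl (E)-dec-2-enoate
Product: 23 methyl (S)-3-methyldecanoate
Conditions: MeMgBr, CuI (2 mol %), (S)-Tol-BINAP (3 mol %), t-BuOMe, −20 °C
Reagents that add atoms: methylmagnesium bromide, C[Mg]Br
Why: Asymmetric conjugate addition of a Grignard reagent catalysed by monovalent copper with a chiral bisphosphine, using the CuI/Tol-BINAP system because it turns over the sluggish MeMgBr with (E)-unsaturated methyl esters, the ligand choosing the face of C3 that receives the methyl group and so setting (S)-C9′.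

Step 17
Reactants: 23 methyl (S)-3-methyldecanoate
Product: 24 (S)-3-methyldecanal
Conditions: i-Bu2AlH (1.05 equiv), CH2Cl2, −78 °C; MeOH, aq. potassium sodium tartrate
Reagents that add atoms: none
Why: Partial ester reduction with i-Bu2AlH stops at −78 °C at the tetrahedral aluminium hemiacetal, which releases the aldehyde only on work-up.

Step 18
Reactants: 24 (S)-3-methyldecanal
Product: 26 (4S,6S)-6-methyltridec-1-en-4-ol, via borinic ester 25 (not isolated)
Conditions: (−)-Ipc2B(allyl) [(+)-α-pinene series], Et2O, −78 °C; then NaOH, H2O2, 0 °C to rt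
Reagents that add atoms: (−)-B-allyldiisopinocampheylborane, C=CCB([C@@H]1C[C@@H]2C[C@H]([C@H]1C)C2(C)C)[C@@H]1C[C@@H]2C[C@H]([C@H]1C)C2(C)C
Why: Brown allylation through a chair Zimmerman–Traxler transition state is reagent-controlled, the (+)-α-pinene-derived borane attacking the Si face of aliphatic aldehydes and so setting the (4S) carbinol (future (R)-C7′), with little influence from the remote methyl centre.

Step 19
Reactants: 26 (4S,6S)-6-methyltridec-1-en-4-ol
Product: 27 (4S,6S)-4-methoxy-6-methyltridec-1-ene
Conditions: NaH, MeI, THF, 0 °C to rt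
Reagents that add atoms: iodomethane, CI
Why: Williamson etherification at oxygen, which leaves the C–O stereocentre untouched.

Step 20
Reactants: 27 (4S,6S)-4-methoxy-6-methyltridec-1-ene
Product: 29 (3R,5S)-3-methoxy-5-methyldodecanal, via secondary ozonide 28 (not isolated)
Conditions: O3, CH2Cl2, −78 °C; PPh3, −78 °C to rt
Reagents that add atoms: ozone, [O-][O+]=O
Why: Ozonolysis with reductive work-up cleaves the only alkene, and neutral reduction with PPh3 avoids loss of methanol from the beta-methoxy aldehyde.

Step 21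
Reactants: 29 (3R,5S)-3-methoxy-5-methyldodecanal
Product: 30 (5R,7S)-5-methoxy-7-methyltetradec-1-en-3-ol (both C3 epimers)
Conditions: CH2=CHMgBr, THF, −78 °C
Reagents that add atoms: vinylmagnesium bromide, C=C[Mg]Br
Why: Grignard 1,2-addition at low temperature outruns beta-elimination, and the new carbinol centre needs no control because step 22 erases it.

Step 22
Reactants: 30 (5R,7S)-5-methoxy-7-methyltetradec-1-en-3-ol
Product: 32 ethyl (4E,7R,9S)-7-methoxy-9-methylhexadec-4-enoate, via mixed ketene acetal 31 (not isolated)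
Conditions: MeC(OEt)3, EtCO2H (cat.), 140 °C, EtOH distilled off
Reagents that add atoms: triethyl orthoacetate, CCOC(C)(OCC)OCC
Why: Johnson–Claisen rearrangement forms C2′–C3′ through a chair transition state with the alkyl chain equatorial, so both carbinol epimers should converge on the (E)-alkene.

Step 23
Reactants: 32 ethyl (4E,7R,9S)-7-methoxy-9-methylhexadec-4-enoate
Product: 33 (4E,7R,9S)-7-methoxy-9-methylhexadec-4-enoic acid
Conditions: LiOH, THF–MeOH–H2O, rt; 1 M HCl to pH 3
Reagents that add atoms: lithium hydroxide, [Li+].[OH-]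
Why: Ester saponification, in which the isolated alkene cannot move into conjugation under these mild conditions.

Step 24
Reactants: 33 (4E,7R,9S)-7-methoxy-9-methylhexadec-4-enoic acid; 21 the amino diol enone hydrochloride
Product: 35 (4E,7R,9S)-N-{(1S,2R)-1-hydroxy-1-[(3S,4R)-4-hydroxy-3,5,5-trimethyl-6-oxocyclohex-1-en-1-yl]-3-methoxypropan-2-yl}-7-methoxy-9-methylhexadec-4-enamide (target), via benzotriazolyl ester 34 (not isolated)
Conditions: 33, EDC·HCl, HOBt, CH2Cl2–DMF, 0 °C; then 21; i-Pr2NEt added slowly, 0 °C to rt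
Reagents that add atoms: none
Why: Carbodiimide/HOBt amide coupling with the acid activated first and the base added last, so each amine molecule set free meets the active ester before it can attack C1 or C3, and the benzotriazolyl ester acylates nitrogen in preference to the two secondary hydroxyls.

**Compound list**
1 | methyl (S)-3-hydroxy-2-methylpropanoate | COC(=O)[C@@H](C)CO | starting material
2 | methyl (S)-3-(benzyloxy)-2-methylpropanoate | COC(=O)[C@@H](C)COCc1ccccc1 | intermediate
3 | (R)-3-(benzyloxy)-2-methylpropan-1-ol | OC[C@@H](C)COCc1ccccc1 | intermediate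
4 | (S)-3-(benzyloxy)-2-methylpropanal | O=C[C@@H](C)COCc1ccccc1 | intermediate
5 | 3-methylbutan-2-one | CC(=O)C(C)C | starting material
6 | 3-methyl-2-(trimethylsilyloxy)but-2-ene | CC(O[Si](C)(C)C)=C(C)C | intermediate
7 | (4R,5S)-6-(benzyloxy)-4-hydroxy-3,3,5-trimethylhexan-2-one | CC(=O)C(C)(C)[C@H](O)[C@@H](C)COCc1ccccc1 | intermediate
8 | (4R,5S)-6-(benzyloxy)-4-(tert-butyldimethylsilyloxy)-3,3,5-trimethylhexan-2-one | CC(=O)C(C)(C)[C@H](O[Si](C)(C)C(C)(C)C)[C@@H](C)COCc1ccccc1 | intermediate
9 | O-methyl-D-serine, (R)-2-amino-3-methoxypropanoic acid | COC[C@@H](N)C(=O)O | starting material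
10 | benzyl (R)-2-(dibenzylamino)-3-methoxypropanoate | COC[C@@H](N(Cc1ccccc1)Cc1ccccc1)C(=O)OCc1ccccc1 | intermediate
11 | (S)-2-(dibenzylamino)-3-methoxypropan-1-ol | COC[C@@H](N(Cc1ccccc1)Cc1ccccc1)CO | intermediate
12 | (R)-2-(dibenzylamino)-3-methoxypropanal | COC[C@@H](N(Cc1ccccc1)Cc1ccccc1)C=O | intermediate
13 | lithium enolate of 8 (C1=C2 enolate, not isolated) | [Li]OC(=C)C(C)(C)[C@H](O[Si](C)(C)C(C)(C)C)[C@@H](C)COCc1ccccc1 | intermediate
14 | (2S,3R,7S,8R)-1-(benzyloxy)-3-(tert-butyldimethylsilyloxy)-8-(dibenzylamino)-7-hydroxy-9-methoxy-2,4,4-trimethylnonan-5-one | COC[C@@H](N(Cc1ccccc1)Cc1ccccc1)[C@@H](O)CC(=O)C(C)(C)[C@H](O[Si](C)(C)C(C)(C)C)[C@@H](C)COCc1ccccc1 | intermediate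
15 | (2S,3R,7S,8R)-1-(benzyloxy)-3,7-bis(tert-butyldimethylsilyloxy)-8-(dibenzylamino)-9-methoxy-2,4,4-trimethylnonan-5-one | COC[C@@H](N(Cc1ccccc1)Cc1ccccc1)[C@@H](O[Si](C)(C)C(C)(C)C)CC(=O)C(C)(C)[C@H](O[Si](C)(C)C(C)(C)C)[C@@H](C)COCc1ccccc1 | intermediate
16 | (2S,3R,7S,8R)-8-amino-3,7-bis(tert-butyldimethylsilyloxy)-1-hydroxy-9-methoxy-2,4,4-trimethylnonan-5-one (not isolated) | COC[C@@H](N)[C@@H](O[Si](C)(C)C(C)(C)C)CC(=O)C(C)(C)[C@H](O[Si](C)(C)C(C)(C)C)[C@@H](C)CO | intermediate
17 | tert-butyl [(2R,3S,7R,8S)-3,7-bis(tert-butyldimethylsilyloxy)-9-hydroxy-1-methoxy-6,6,8-trimethyl-5-oxononan-2-yl]carbamate | COC[C@@H](NC(=O)OC(C)(C)C)[C@@H](O[Si](C)(C)C(C)(C)C)CC(=O)C(C)(C)[C@H](O[Si](C)(C)C(C)(C)C)[C@@H](C)CO | intermediate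
18 | tert-butyl [(2R,3S,7R,8R)-3,7-bis(tert-butyldimethylsilyloxy)-1-methoxy-6,6,8-trimethyl-5,9-dioxononan-2-yl]carbamate | COC[C@@H](NC(=O)OC(C)(C)C)[C@@H](O[Si](C)(C)C(C)(C)C)CC(=O)C(C)(C)[C@H](O[Si](C)(C)C(C)(C)C)[C@@H](C)C=O | intermediate
19 | ring-closed Mannich base: 20 with H at C2 and NBn2 at C3 in place of the double bond, C2 and C3 undefined and of no consequence (not isolated) | COC[C@@H](NC(=O)OC(C)(C)C)[C@@H](O[Si](C)(C)C(C)(C)C)C1C(N(Cc2ccccc2)Cc2ccccc2)[C@H](C)[C@@H](O[Si](C)(C)C(C)(C)C)C(C)(C)C1=O | intermediate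
20 | tert-butyl {(1S,2R)-1-(tert-butyldimethylsilyloxy)-1-[(3S,4R)-4-(tert-butyldimethylsilyloxy)-3,5,5-trimethyl-6-oxocyclohex-1-en-1-yl]-3-methoxypropan-2-yl}carbamate | COC[C@@H](NC(=O)OC(C)(C)C)[C@@H](O[Si](C)(C)C(C)(C)C)C1=C[C@H](C)[C@@H](O[Si](C)(C)C(C)(C)C)C(C)(C)C1=O | intermediate
21 | (4S,5R)-2-[(1S,2R)-2-amino-1-hydroxy-3-methoxypropyl]-5-hydroxy-4,6,6-trimethylcyclohex-2-en-1-one hydrochloride | COC[C@@H](N)[C@@H](O)C1=C[C@H](C)[C@@H](O)C(C)(C)C1=O.Cl | intermediate
22 | methyl (E)-dec-2-enoate | CCCCCCC/C=C/C(=O)OC | starting material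
23 | methyl (S)-3-methyldecanoate | CCCCCCC[C@H](C)CC(=O)OC | intermediate
24 | (S)-3-methyldecanal | CCCCCCC[C@H](C)CC=O | intermediate
25 | diisopinocampheylborinic ester of 26 (not isolated) | CCCCCCC[C@H](C)C[C@H](CC=C)OB([C@@H]1C[C@@H]2C[C@H]([C@H]1C)C2(C)C)[C@@H]1C[C@@H]2C[C@H]([C@H]1C)C2(C)C | intermediate
26 | (4S,6S)-6-methyltridec-1-en-4-ol | CCCCCCC[C@H](C)C[C@H](CC=C)O | intermediate
27 | (4S,6S)-4-methoxy-6-methyltridec-1-ene | CCCCCCC[C@H](C)C[C@H](CC=C)OC | intermediate
28 | 3-[(2R,4S)-2-methoxy-4-methylundecyl]-1,2,4-trioxolane, ring carbon undefined (not isolated) | CCCCCCC[C@H](C)C[C@H](CC1OCOO1)OC | intermediate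
29 | (3R,5S)-3-methoxy-5-methyldodecanal | CCCCCCC[C@H](C)C[C@H](CC=O)OC | intermediate
30 | (5R,7S)-5-methoxy-7-methyltetradec-1-en-3-ol, both C3 epimers | CCCCCCC[C@H](C)C[C@H](CC(O)C=C)OC | intermediate
31 | ethyl ketene acetal of 30, O-(1-ethoxyvinyl) ether (not isolated) | CCCCCCC[C@H](C)C[C@H](CC(C=C)OC(=C)OCC)OC | intermediate
32 | ethyl (4E,7R,9S)-7-methoxy-9-methylhexadec-4-enoate | CCCCCCC[C@H](C)C[C@H](C/C=C/CCC(=O)OCC)OC | intermediate
33 | (4E,7R,9S)-7-methoxy-9-methylhexadec-4-enoic acid | CCCCCCC[C@H](C)C[C@H](C/C=C/CCC(=O)O)OC | intermediate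
34 | benzotriazol-1-yl (4E,7R,9S)-7-methoxy-9-methylhexadec-4-enoate (not isolated) | CCCCCCC[C@H](C)C[C@H](C/C=C/CCC(=O)On1nnc2ccccc12)OC | intermediate
35 | (4E,7R,9S)-N-{(1S,2R)-1-hydroxy-1-[(3S,4R)-4-hydroxy-3,5,5-trimethyl-6-oxocyclohex-1-en-1-yl]-3-methoxypropan-2-yl}-7-methoxy-9-methylhexadec-4-enamide | CCCCCCC[C@H](C)C[C@H](C/C=C/CCC(=O)N[C@H](COC)[C@@H](O)C1=C[C@H](C)[C@@H](O)C(C)(C)C1=O)OC | target

**Step count**
- Total: 24 steps.
- Longest linear sequence: 12 steps from 1 (steps 1, 2, 3, 5, 6, 10, 11, 12, 13, 14, 15, 24).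
- The acid branch needs 9 steps to the target.
- The serine branch joins after 3 steps.

**Steps most likely to fail**

Step 14. The crowded C2–C3 bond formation may be slower than enamine formation at the aldehyde. That would bring epimerisation at C4 and then loss of the C5 silyloxy group. It may also be slower than expulsion of the C7 silyloxy group from the ketone enol.

The fallback sets out from 18 and comes back at 20. It closes the same C2=C3 bond by ring-closing metathesis instead of a carbonyl condensation.
- The aldehyde of 18 is methylenated with Ph3P=CH2 in THF at low temperature. The hindered C1 ketone stays untouched, and the product is the terminal alkene tert-butyl [(2R,3S,7R,8S)-3,7-bis(tert-butyldimethylsilyloxy)-1-methoxy-6,6,8-trimethyl-5-oxodec-9-en-2-yl]carbamate F1, which no longer has an acidic C4 hydrogen.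
- C2 is then methylenated with paraformaldehyde and i-Pr2NH2+ CF3CO2− in hot THF (Mannich–elimination) to the alpha-methylene ketone F2.
- The second-generation Hoveyda–Grubbs catalyst in warm toluene joins the two terminal alkenes with loss of ethene and should give 20.

Step 15. Cleavage of the crowded C5 silyl ether may stay incomplete under conditions that the hydroxyalkyl enone still tolerates. Any nitrogen that becomes free during isolation may also close onto C1.

The fallback sets out from 20 and comes back at 35. It changes the order of events so that the unprotected amino diol is never handled.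
- TMSOTf and 2,6-lutidine in CH2Cl2 convert the tert-butyl carbamate alone into the trimethylsilyl carbamate F3.
- Methanol releases the bis-silylated amine F4.
- F4 is acylated at once with the preformed ester 34 to the bis-silylated amide F5.
- The two silyl ethers are then removed from this neutral amide with HF·pyridine in THF to give 35.

Step 5. Facial selectivity under pure substrate control may be poor, and residual less substituted enol silane may lead to a regioisomeric aldol.

The fallback sets out from 4 and comes back at 8. It replaces the aldol by a reagent-controlled allylboration.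
- B-(3-methylbut-2-enyl)diisopinocampheylborane of the (+)-α-pinene series adds to 4 through its gamma carbon. This forms C5–C6 and quaternary C6 and gives the borinic ester F6.
- Oxidative work-up with NaOH and H2O2 gives the homoallylic alcohol (2S,3R)-1-(benzyloxy)-2,4,4-trimethylhex-5-en-3-ol F7, the sense of the reagent matching the Felkin–Anh preference.
- Silylation with TBSOTf and 2,6-lutidine gives the silyl ether F8.
- Tsuji–Wacker oxidation (PdCl2, CuCl, O2, DMF–H2O) turns the vinyl group into the methyl ketone 8.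

**Further compounds**
F1 | step 14 | tert-butyl [(2R,3S,7R,8S)-3,7-bis(tert-butyldimethylsilyloxy)-1-methoxy-6,6,8-trimethyl-5-oxodec-9-en-2-yl]carbamate | COC[C@@H](NC(=O)OC(C)(C)C)[C@@H](O[Si](C)(C)C(C)(C)C)CC(=O)C(C)(C)[C@H](O[Si](C)(C)C(C)(C)C)[C@@H](C)C=C
F2 | step 14 | tert-butyl [(2R,3S,7R,8S)-3,7-bis(tert-butyldimethylsilyloxy)-1-methoxy-6,6,8-trimethyl-4-methylidene-5-oxodec-9-en-2-yl]carbamate | COC[C@@H](NC(=O)OC(C)(C)C)[C@@H](O[Si](C)(C)C(C)(C)C)C(=C)C(=O)C(C)(C)[C@H](O[Si](C)(C)C(C)(C)C)[C@@H](C)C=C
F3 | step 15 | trimethylsilyl carbamate corresponding to 20 | COC[C@@H](NC(=O)O[Si](C)(C)C)[C@@H](O[Si](C)(C)C(C)(C)C)C1=C[C@H](C)[C@@H](O[Si](C)(C)C(C)(C)C)C(C)(C)C1=O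
F4 | step 15 | (4S,5R)-2-[(1S,2R)-2-amino-1-(tert-butyldimethylsilyloxy)-3-methoxypropyl]-5-(tert-butyldimethylsilyloxy)-4,6,6-trimethylcyclohex-2-en-1-one | COC[C@@H](N)[C@@H](O[Si](C)(C)C(C)(C)C)C1=C[C@H](C)[C@@H](O[Si](C)(C)C(C)(C)C)C(C)(C)C1=O
F5 | step 15 | C5,C7-bis(tert-butyldimethylsilyl) ether of 35 | CCCCCCC[C@H](C)C[C@H](C/C=C/CCC(=O)N[C@H](COC)[C@@H](O[Si](C)(C)C(C)(C)C)C1=C[C@H](C)[C@@H](O[Si](C)(C)C(C)(C)C)C(C)(C)C1=O)OC
F6 | step 5 | diisopinocampheylborinic ester of F7 | C=CC(C)(C)[C@H](OB([C@@H]1C[C@@H]2C[C@H]([C@H]1C)C2(C)C)[C@@H]1C[C@@H]2C[C@H]([C@H]1C)C2(C)C)[C@@H](C)COCc1ccccc1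
F7 | step 5 | (2S,3R)-1-(benzyloxy)-2,4,4-trimethylhex-5-en-3-ol | C=CC(C)(C)[C@H](O)[C@@H](C)COCc1ccccc1
F8 | step 5 | tert-butyldimethylsilyl ether of F7 | C=CC(C)(C)[C@H](O[Si](C)(C)C(C)(C)C)[C@@H](C)COCc1ccccc1
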